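The numbers in the tables are simulated on assumed constants, noise included.

A parabola through the larch readings ends in an impossibility: J at 12.0 min, scaled with the square of time, reaches 156% of the Q charged by 40 min, which is over the charge.

| flask | Q | E | G | remark | time |
|---|---|---|---|---|---|
| larch | 2 M | 100 mM | 54 mM | run made earlier |  |
| flask | 2.0 M | 100 mM | 36 mM |  | 40 min |

larch run (percent of the Q charged)

| time / min | J / % | Q / % |
|---|---|---|
| 1.00 | 0 | 98 |
| 3.00 | 1 | 98 |
| 6.00 | 5 | 95 |
| 8.00 | 7 | 93 |
| 12.0 | 14 | 86 |

(standard deviation of a reading: 1.5 percentage points)

- the average divides the monomer in chains by the number of chains begun, living and dead together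
- the earlier runs do not show the number of chains; that part of a forecast is a guess

- average number of monomer units in a chain (chains begun, living or dead) at 40 min
- part of the Q that has reacted at 40 min

Inside the larch run the parabola gives 6.24% at 8.00 min against a reading of 7%; beyond that run it cheats, with J over the charge at 40 min. The second way, reckoned here and not the forecast's, supposes that G titrates E one for one and that the remaining E starts chains. The free share, the part of the E charge left once G has taken its equal amount, is 64.0% in the flask and 46.0% in larch.

Between 8.00 min and 12.0 min, larch loses Q with a pseudo-first-order constant of 0.0196 min⁻¹, a reading that carries a scatter of 1.5 percentage points on each point. Scaled by the free shares to 0.0272 min⁻¹ and held for 40 min, it gives an estimated c of 66.3%, which stays under the charge. With each free E counted as one chain, dp comes to 20.7.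

The forecast is lower on both, with dp 14 and c 50%, and it says: “That lag probably reflects G being used up”.

The flask gives dp 22.8 and c 64.5%.

    Q + E → Z + J (k = 8.60 × 10⁻⁴ M⁻¹ s⁻¹)
    Q + Z → J + Z, rate k2*[Z]*[Q] (k = 0.00940 M⁻¹ s⁻¹)
    E + G → X (k = 21.0 M⁻¹ s⁻¹)
    Q + E → L (k = 6.60 × 10⁻⁵ M⁻¹ s⁻¹)

In the flask at 40.0 min, Z, L and unspent E together hold 64.0% of the E charge, against a free share of 64.0%, while G stands at 0% and X at 0.0360 M. The neighbouring flask, with 0.0090 M of G, has a free share of 91.0%. The same scaling gives c of 78.7% and dp 17.3. That flask gives c 76.5% and dp 19.5, and its Z, L and unspent E hold 91.0% of the E charge.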